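**Retrosynthetic overview**

- The target is cut at the bond between the 3,4,5-trimethoxyphenyl ipso carbon and C2 of the oxolane ring: aryllithium 12 plus the cis-3,4-disubstituted γ-lactone 10, whose carbonyl carbon is C2. One flask operation (addition, then silane reduction of the lactol) joins the fragments and sets C2.
- The feature that allows this: C2 is the one ring carbon bonded to both the ring oxygen O1 and the aryl ring, so it can be carried as the lactone C2(=O)–O1. The CH2O group on C3 and the benzyl group on C4 lie on one face of the oxolane ring, so the 2-aryl oxocarbenium ion can only take hydride on the other face, which gives the all-cis array.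
- The cis C3/C4 pair comes from syn-hydrogenation of an exocyclic silyloxymethylidene lactone anti to the C4 benzyl group. C4, C5 and the benzylic CH2 come from (R)-epichlorohydrin, through a cyclopropane-fused lactone that an aryl copper reagent opens.
- Ring order: the oxolane ring is formed first (step 1, as a γ-lactone fused to a temporary cyclopropane); the cyclopropane is opened in step 2; no ring is formed afterwards; both benzene rings are purchased.

Key step: step 6

Remark (assumption): in step 1 the malonate anion is assumed to attack the epoxide CH2 of 2 first, which is the pathway that leads from (R)-epichlorohydrin to the (4R) lactone series; the alkene geometry of 9 (drawn E) is immaterial because step 5 removes it.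

**Route**

Step 1
Reactants: 1 dimethyl malonate; 2 (R)-epichlorohydrin
Product: 3 methyl (1S,5R)-2-oxo-3-oxabicyclo[3.1.0]hexane-1-carboxylate
Conditions: NaOMe, MeOH, reflux
Reagents that add atoms: none
Why: Tandem alkylation in which the malonate anion should open the epoxide at its CH2 terminus, the alkoxide re-closes onto CH2Cl to a new epoxide, a 3-exo-tet SN2 attack of the malonate carbanion inverts the stereocentre and forms the cyclopropane, and the freed alkoxide lactonises onto the cis ester, so the stereocentre of 2 becomes C5 of 3 and later C4 of the target.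

Step 2
Reactants: 3 methyl (1S,5R)-2-oxo-3-oxabicyclo[3.1.0]hexane-1-carboxylate; 4 4-bromo-1,2-dimethoxybenzene
Product: 6 methyl (3S,4R)-4-[(3,4-dimethoxyphenyl)methyl]-2-oxooxolane-3-carboxylate (trans), via (3,4-dimethoxyphenyl)magnesium bromide 5 (not isolated)
Conditions: 4, Mg, THF, 40 °C; then 3, CuI (10 mol%), THF, −30 °C; 1 M HCl
Reagents that add atoms: none
Why: Copper-catalysed homoconjugate addition of the Grignard reagent to the doubly activated cyclopropane should occur at the unsubstituted CH2 with cleavage of the bond to the malonate carbon, so the ring-fusion CH is untouched and becomes C4 (R), while protonation of the stabilised enolate gives the trans ester at a centre that step 3 removes.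

Step 3
Reactants: 6 methyl (3S,4R)-4-[(3,4-dimethoxyphenyl)methyl]-2-oxooxolane-3-carboxylate
Product: 7 (4R)-4-[(3,4-dimethoxyphenyl)methyl]oxolan-2-one
Conditions: LiCl, DMSO, H2O, 140 °C
Reagents that add atoms: none
Why: Krapcho dealkoxycarbonylation, in which chloride demethylates the malonate-type ester and the carboxylate loses CO2, should leave the lactone and the C4 stereocentre (not alpha to a carbonyl) unchanged.

Step 4
Reactants: 7 (4R)-4-[(3,4-dimethoxyphenyl)methyl]oxolan-2-one
Product: 9 (3E,4R)-4-[(3,4-dimethoxyphenyl)methyl]-3-{[tri(propan-2-yl)silyl]oxymethylidene}oxolan-2-one, via sodium hydroxymethylidene-lactone enolate 8 (not isolated)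
Conditions: NaH, HCO2Et, THF, 0 °C to rt; then i-Pr3SiCl, DMF, 0 °C to rt
Reagents that add atoms: ethyl formate CCOC=O; chlorotri(propan-2-yl)silane CC(C)[Si](Cl)(C(C)C)C(C)C
Why: Claisen-type formylation of the lactone enolate at its only alpha position should give the sodium formyl enolate, a vinylogous carboxylate that is silylated on oxygen to the push-pull enol ether carrying the future hydroxymethyl carbon.

Step 5
Reactants: 9 (3E,4R)-4-[(3,4-dimethoxyphenyl)methyl]-3-{[tri(propan-2-yl)silyl]oxymethylidene}oxolan-2-one
Product: 10 (3R,4R)-4-[(3,4-dimethoxyphenyl)methyl]-3-{[tri(propan-2-yl)silyl]oxymethyl}oxolan-2-one (cis)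
Conditions: H2 (3 atm), Rh/Al2O3, EtOAc, rt
Reagents that add atoms: none
Why: Heterogeneous syn-hydrogenation of the exocyclic alkene should take place on the face anti to the C4 benzyl group, which puts H3 trans and the CH2OSi group cis to the benzyl group as is usual for alpha-alkylidene beta-benzyl butyrolactones, with rhodium chosen to limit C–O hydrogenolysis and double-bond migration.

Step 6
Reactants: 10 (3R,4R)-4-[(3,4-dimethoxyphenyl)methyl]-3-{[tri(propan-2-yl)silyl]oxymethyl}oxolan-2-one; 11 5-bromo-1,2,3-trimethoxybenzene
Product: 15 {[(2R,3R,4R)-4-[(3,4-dimethoxyphenyl)methyl]-2-(3,4,5-trimethoxyphenyl)oxolan-3-yl]methoxy}tri(propan-2-yl)silane, via (3,4,5-trimethoxyphenyl)lithium 12 (not isolated), via lactol lithium salt 13 (not isolated), via oxocarbenium ion 14 (not isolated)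
Conditions: 11, n-BuLi, THF/toluene (1:4), −78 °C; 10, −78 °C; then Et3SiH (excess), BF3·OEt2 (excess), CH2Cl2, −78 °C; Et3N then aq. NaHCO3 at −78 °C
Reagents that add atoms: none
Why: Bromine–lithium exchange on 11 gives aryllithium 12, whose single addition to the lactone carbonyl C2 of 10 makes the aryl–C2 bond and gives the lithium lactolate 13; BF3·OEt2 then ionises 13 to the planar 2-aryl oxocarbenium ion 14, which Et3SiH reduces by hydride transfer. The closest known reaction type is aryllithium addition to a lactone followed by silane/Lewis-acid reduction of the lactol, as used for C-aryl glycosides and 2-aryl oxolane lignans. No ring is closed: the oxolane ring is the lactone ring of 10 carried through with O1–C2 intact. The one new stereocentre, C2, is under substrate control: the C3 CH2OSi group (pseudoaxial, to avoid allylic strain with the coplanar aryl ring) and the C4 benzyl group occupy the same face of 14, so hydride should enter from the free face (inside attack on the C4-flap envelope) and the aryl group ends up cis to both, giving 2R. The step is stereoconvergent, because both anomers of 13 and its open hydroxy ketone form all pass through 14. It needs kinetic control, with hydride capture faster than loss of H3 from 14 (C3 epimerisation through the enol ether) and faster than re-ionisation of the benzylic C2–O bond of 15, which the low temperature, silane present in excess before the Lewis acid, the cold basic quench and the weakly cation-stabilising 3,4,5-trimethoxyphenyl ring should secure.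

Step 7
Reactants: 15 {[(2R,3R,4R)-4-[(3,4-dimethoxyphenyl)methyl]-2-(3,4,5-trimethoxyphenyl)oxolan-3-yl]methoxy}tri(propan-2-yl)silane
Product: 16 [(2R,3R,4R)-4-[(3,4-dimethoxyphenyl)methyl]-2-(3,4,5-trimethoxyphenyl)oxolan-3-yl]methanol
Conditions: Bu4NF, THF, 0 °C to rt
Reagents that add atoms: none
Why: Fluoride-mediated cleavage of the primary silyl ether is non-acidic and should not touch the benzylic C2–O bond or any stereocentre.

**Compound list**

1 | dimethyl malonate | COC(=O)CC(=O)OC | starting material
2 | (R)-epichlorohydrin, (2R)-2-(chloromethyl)oxirane | ClC[C@H]1CO1 | starting material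
3 | methyl (1S,5R)-2-oxo-3-oxabicyclo[3.1.0]hexane-1-carboxylate | COC(=O)[C@]12C[C@H]1COC2=O | intermediate
4 | 4-bromo-1,2-dimethoxybenzene | COc1ccc(Br)cc1OC | starting material
5 | (3,4-dimethoxyphenyl)magnesium bromide | COc1ccc([Mg]Br)cc1OC | intermediate
6 | methyl (3S,4R)-4-[(3,4-dimethoxyphenyl)methyl]-2-oxooxolane-3-carboxylate (trans; C3 epimerisable) | COc1ccc(C[C@H]2COC(=O)[C@@H]2C(=O)OC)cc1OC | intermediate
7 | (4R)-4-[(3,4-dimethoxyphenyl)methyl]oxolan-2-one | COc1ccc(C[C@H]2COC(=O)C2)cc1OC | intermediate
8 | sodium enolate of the 3-formyl derivative of 7 (sodium [(4R)-4-[(3,4-dimethoxyphenyl)methyl]-2-oxooxolan-3-ylidene]methanolate) | COc1ccc(C[C@H]2COC(=O)C2=C[O-])cc1OC.[Na+] | intermediate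
9 | (3E,4R)-4-[(3,4-dimethoxyphenyl)methyl]-3-{[tri(propan-2-yl)silyl]oxymethylidene}oxolan-2-one | COc1ccc(C[C@H]2COC(=O)/C2=C/O[Si](C(C)C)(C(C)C)C(C)C)cc1OC | intermediate
10 | (3R,4R)-4-[(3,4-dimethoxyphenyl)methyl]-3-{[tri(propan-2-yl)silyl]oxymethyl}oxolan-2-one (3,4-cis) | COc1ccc(C[C@H]2COC(=O)[C@H]2CO[Si](C(C)C)(C(C)C)C(C)C)cc1OC | intermediate
11 | 5-bromo-1,2,3-trimethoxybenzene | COc1cc(Br)cc(OC)c1OC | starting material
12 | (3,4,5-trimethoxyphenyl)lithium | [Li]c1cc(OC)c(OC)c(OC)c1 | intermediate
13 | (3R,4R)-4-[(3,4-dimethoxyphenyl)methyl]-3-{[tri(propan-2-yl)silyl]oxymethyl}-2-(3,4,5-trimethoxyphenyl)oxolan-2-ol (lactol, both configurations at C2; present in the flask as its lithium alkoxide) | COc1ccc(C[C@H]2COC(O)(c3cc(OC)c(OC)c(OC)c3)[C@H]2CO[Si](C(C)C)(C(C)C)C(C)C)cc1OC | intermediate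
14 | cyclic 2-aryl oxocarbenium ion from 13 (O1=C2 cation bearing the 3,4,5-trimethoxyphenyl group; C3 R and C4 R unchanged) | COc1ccc(C[C@H]2C[O+]=C(c3cc(OC)c(OC)c(OC)c3)[C@H]2CO[Si](C(C)C)(C(C)C)C(C)C)cc1OC | intermediate
15 | {[(2R,3R,4R)-4-[(3,4-dimethoxyphenyl)methyl]-2-(3,4,5-trimethoxyphenyl)oxolan-3-yl]methoxy}tri(propan-2-yl)silane (all-cis) | COc1ccc(C[C@H]2CO[C@@H](c3cc(OC)c(OC)c(OC)c3)[C@H]2CO[Si](C(C)C)(C(C)C)C(C)C)cc1OC | intermediate
16 | [(2R,3R,4R)-4-[(3,4-dimethoxyphenyl)methyl]-2-(3,4,5-trimethoxyphenyl)oxolan-3-yl]methanol (all-cis) | COc1ccc(C[C@H]2CO[C@@H](c3cc(OC)c(OC)c(OC)c3)[C@H]2CO)cc1OC | target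

**Step count and risks**

Total step count: 7. Longest linear sequence: 7 steps (1 and 2 → 3 → 6 → 7 → 9 → 10 → 15 → 16); the aryl bromides 4 and 11 enter directly.

Steps most likely to fail:

1. Step 6 (key step). Three processes threaten it: enolisation of the lactone by the aryllithium instead of addition; loss of H3 from the oxocarbenium ion with reprotonation, which would epimerise C3 before hydride arrives; and acid-induced re-opening of the benzylic C2–O bond of the product, leading to C2 epimerisation or Friedel–Crafts closure onto the dimethoxybenzyl ring. The fallback sets out from 10 and comes back at 15, and takes the stereochemistry from alkene hydrogenation instead of cation reduction. Aryllithium 12 is added to 10 and the mixture is quenched with aqueous NH4Cl so that lactol 13 can be isolated. Dehydration with MsCl/Et3N in CH2Cl2 at 0 °C should give the enol ether {[(4R)-4-[(3,4-dimethoxyphenyl)methyl]-2-(3,4,5-trimethoxyphenyl)-4,5-dihydrofuran-3-yl]methoxy}tri(propan-2-yl)silane F1. Hydrogenation of F1 (H2, Rh/Al2O3, EtOAc with a trace of Et3N) from the face anti to the C4 benzyl group should set C2 and C3 together and give all-cis 15, whatever the C3 configuration was beforehand.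

2. Step 5. Possible failures are poor facial selectivity, migration of the exocyclic double bond into the ring (which would erase the C4 stereocentre), hydrogenolysis of the vinylic C–O bond, or hydrolytic loss of the silyl enol ether made in step 4. The fallback sets out from 7, bypasses 9, and comes back at 10, using kinetic enolate protonation instead of hydrogenation. Deprotonation of 7 with LiN(i-Pr)2 in THF at −78 °C and addition of gaseous formaldehyde should give the trans aldol product (3S,4R)-4-[(3,4-dimethoxyphenyl)methyl]-3-(hydroxymethyl)oxolan-2-one F2. Silylation with i-Pr3SiCl and imidazole in DMF should give (3S,4R)-4-[(3,4-dimethoxyphenyl)methyl]-3-{[tri(propan-2-yl)silyl]oxymethyl}oxolan-2-one F3. Renewed deprotonation of F3 with LiN(i-Pr)2 at −78 °C and quenching with the hindered acid 2,6-di-tert-butyl-4-methylphenol should protonate the enolate anti to the benzyl group and give cis lactone 10.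

3. Step 2. Possible failures are direct 1,2-addition of the aryl Grignard reagent to the ester or lactone carbonyl, or slow transfer of the aryl group from copper to the cyclopropane CH2. The fallback sets out from 3 and comes back at 6, replacing the organocopper opening by halide opening and a cross-electrophile coupling. Me3SiI (from Me3SiCl/NaI in MeCN) should open the cyclopropane at its CH2 by SN2 attack of iodide, and methanol work-up should give methyl (3S,4R)-4-(iodomethyl)-2-oxooxolane-3-carboxylate F4. Nickel-catalysed reductive coupling of F4 with 4 (NiI2, 4,4'-di-tert-butyl-2,2'-bipyridine, Zn, N,N-dimethylacetamide, 60 °C) should then give 6.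

**Further compounds**

F1 | step 6 | {[(4R)-4-[(3,4-dimethoxyphenyl)methyl]-2-(3,4,5-trimethoxyphenyl)-4,5-dihydrofuran-3-yl]methoxy}tri(propan-2-yl)silane | COc1ccc(C[C@H]2COC(c3cc(OC)c(OC)c(OC)c3)=C2CO[Si](C(C)C)(C(C)C)C(C)C)cc1OC
F2 | step 5 | (3S,4R)-4-[(3,4-dimethoxyphenyl)methyl]-3-(hydroxymethyl)oxolan-2-one | COc1ccc(C[C@H]2COC(=O)[C@@H]2CO)cc1OC
F3 | step 5 | (3S,4R)-4-[(3,4-dimethoxyphenyl)methyl]-3-{[tri(propan-2-yl)silyl]oxymethyl}oxolan-2-one | COc1ccc(C[C@H]2COC(=O)[C@@H]2CO[Si](C(C)C)(C(C)C)C(C)C)cc1OC
F4 | step 2 | methyl (3S,4R)-4-(iodomethyl)-2-oxooxolane-3-carboxylate | IC[C@H]1COC(=O)[C@@H]1C(=O)OC
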